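The C8–C9 oxirane is trans-fused to the cycloheptane (oxygen β at C8, α at C9), so it cannot be made from a cycloheptene. It is made first, by Sharpless epoxidation of an (E)-allylic alcohol, and the seven-membered ring (C1, C5–C10) is closed last around it. The disconnection is C1–C10: an intramolecular carbonyl allylation in which a fluxional allylindium spanning C6–C5–C1, generated from a C6 allylic carbonate on the finished cyclopentene, adds through C1 to the epoxy aldehyde C10. This forms the ring, quaternary C1 and the C10 carbinol; the resulting C5=C6 alkene later takes H-5 and O-6 from the C10 oxygen. It exploits the 1,4-related oxygens at C6 and C10 flanking the C1–C5 ring fusion.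

Key step: step 16

Numbering: C1 (quaternary, CH3), C2 (OAc), C3, C4 (OH, iPr), C5 (ring-fusion CH), C6 (ester), C7, C8 and C9 (oxirane; C8 bears CH3), C10 (OH). Faces: β is the face of the C1 methyl group, α the opposite face. Skeleton name used below: daucane = 4-isopropyl-1,8-dimethylbicyclo[5.3.0]decane, numbered as above.

Remark on the target: the descriptors at C8 and C9 are both R, so C7 and C10 are trans on the oxirane (oxygen β at C8, α at C9, 8-methyl α). The route builds this arrangement as written; "8β,9α-epoxy" in the names below means exactly this.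

Step 1
Reactants: 1 (S)-4-(tert-butyldimethylsilyloxy)cyclopent-2-en-1-one
Product: 2 trans-4-(tert-butyldimethylsilyloxy)-3-methyl-1-(trimethylsilyloxy)cyclopent-1-ene
Conditions: MeMgBr, CuBr·SMe2 (10 mol %), TMSCl, THF, −78 °C; Et3N quench
Reagents that add atoms: methylmagnesium bromide, C[Mg]Br; chlorotrimethylsilane, C[Si](C)(C)Cl
Why: Copper-catalysed conjugate addition of the Grignard reagent (TMSCl-accelerated) delivers the methyl group anti to the silyloxy group and traps the enolate regiospecifically as its silyl enol ether, which prevents β-elimination of the silyloxy group, and the new methyl-bearing stereocentre is erased again in step 2.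

Step 2
Reactants: 2 trans-4-(tert-butyldimethylsilyloxy)-3-methyl-1-(trimethylsilyloxy)cyclopent-1-ene
Product: 3 (S)-4-(tert-butyldimethylsilyloxy)-3-methylcyclopent-2-en-1-one
Conditions: Pd(OAc)2 (10 mol %), O2 (1 atm), DMSO, rt
Reagents that add atoms: none
Why: Saegusa–Ito dehydrogenation of the regiodefined silyl enol ether (oxygen as terminal oxidant) re-forms the enone with the methyl group on the β-carbon and leaves the silyloxy stereocentre untouched.

Step 3
Reactants: 3 (S)-4-(tert-butyldimethylsilyloxy)-3-methylcyclopent-2-en-1-one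
Product: 4 (S)-4-(tert-butyldimethylsilyloxy)-2-iodo-3-methylcyclopent-2-en-1-one
Conditions: I2, K2CO3, DMAP (20 mol %), THF/H2O, rt
Reagents that add atoms: iodine, II
Why: α-Iodination of the enone by the DMAP-triggered addition–iodination–elimination sequence (Baylis–Hillman-type activation) should give the α-iodoenone, whose C–I bond later becomes the C5–C6 bond.

Step 4
Reactants: 4 (S)-4-(tert-butyldimethylsilyloxy)-2-iodo-3-methylcyclopent-2-en-1-one
Product: 5 (1S,4S)-4-(tert-butyldimethylsilyloxy)-2-iodo-1-isopropyl-3-methylcyclopent-2-en-1-ol (hydroxyl cis to the silyloxy group)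
Conditions: i-PrMgCl, CeCl3, THF, −78 °C; aq. NH4Cl
Reagents that add atoms: isopropylmagnesium chloride, CC(C)[Mg]Cl
Why: The organocerium reagent (Grignard addition under Imamoto conditions, CeCl3 suppressing enolisation and reduction) adds 1,2 to the hindered ketone on the face anti to the silyloxy group, which sets C4 with its hydroxyl cis to the C2 oxygen.

Step 5
Reactants: 5 (1S,4S)-4-(tert-butyldimethylsilyloxy)-2-iodo-1-isopropyl-3-methylcyclopent-2-en-1-ol
Product: 6 (1S,4S)-2-iodo-1-isopropyl-3-methylcyclopent-2-ene-1,4-diol (cis-diol)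
Conditions: TBAF, AcOH (1:1), THF, 0 °C → rt
Reagents that add atoms: none
Why: Buffered fluoride cleaves the silyl ether without ionising the tertiary allylic alcohol, so that C2 can carry its final acetate from here on.

Step 6
Reactants: 6 (1S,4S)-2-iodo-1-isopropyl-3-methylcyclopent-2-ene-1,4-diol
Product: 7 (1S,4S)-4-hydroxy-3-iodo-4-isopropyl-2-methylcyclopent-2-en-1-yl acetate
Conditions: Ac2O, pyridine, DMAP (cat.), CH2Cl2, 0 °C
Reagents that add atoms: acetic anhydride, CC(=O)OC(C)=O
Why: DMAP-catalysed acetylation is selective for the secondary C2 hydroxyl because the tertiary C4 hydroxyl does not react under these conditions.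

Step 7
Reactants: 8 tert-butyl(but-3-yn-1-yloxy)dimethylsilane
Product: 10 (E)-5-(tert-butyldimethylsilyloxy)-3-methylpent-2-en-1-ol, via alkenylalane 9 (not isolated)
Conditions: Me3Al, Cp2ZrCl2 (0.3 equiv), CH2Cl2, 0 °C → rt; then n-BuLi, (CH2O)n, THF, −78 °C → rt
Reagents that add atoms: trimethylaluminium, C[Al](C)C; formaldehyde (as paraformaldehyde), C=O
Why: Zirconium-catalysed syn-carboalumination of the terminal alkyne (Negishi) places methyl on the internal carbon and aluminium on the terminal one, and the alanate formed with n-BuLi is hydroxymethylated with retention, which fixes the (E)-trisubstituted C8=C9 alkene with C7 and C10 trans.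

Step 8
Reactants: 10 (E)-5-(tert-butyldimethylsilyloxy)-3-methylpent-2-en-1-ol
Product: 11 (E)-tert-butyl{[5-(4-methoxybenzyloxy)-3-methylpent-3-en-1-yl]oxy}dimethylsilane
Conditions: NaH, 4-methoxybenzyl chloride, Bu4NI (cat.), THF/DMF, 0 °C → rt
Reagents that add atoms: 4-methoxybenzyl chloride, COc1ccc(CCl)cc1
Why: Williamson etherification of the allylic alkoxide protects the future C10 oxygen with a group that is later removed oxidatively in the presence of esters and a carbonate.

Step 9
Reactants: 11 (E)-tert-butyl{[5-(4-methoxybenzyloxy)-3-methylpent-3-en-1-yl]oxy}dimethylsilane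
Product: 12 (E)-5-(4-methoxybenzyloxy)-3-methylpent-3-en-1-ol
Conditions: TBAF, AcOH (1:1), THF, rt
Reagents that add atoms: none
Why: Fluoride cleaves the primary silyl ether and leaves the benzyl-type ether and the alkene geometry untouched.

Step 10
Reactants: 12 (E)-5-(4-methoxybenzyloxy)-3-methylpent-3-en-1-ol
Product: 13 (E)-5-(4-methoxybenzyloxy)-3-methylpent-3-enal
Conditions: Dess–Martin periodinane, NaHCO3, CH2Cl2, 0 °C; used at once
Reagents that add atoms: none
Why: Buffered Dess–Martin oxidation gives the β,γ-unsaturated aldehyde under neutral conditions, and immediate use avoids migration of the alkene into conjugation.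

Step 11
Reactants: 7 (1S,4S)-4-hydroxy-3-iodo-4-isopropyl-2-methylcyclopent-2-en-1-yl acetate; 13 (E)-5-(4-methoxybenzyloxy)-3-methylpent-3-enal
Product: 14 (1S,4S)-4-hydroxy-3-[(E)-1-hydroxy-5-(4-methoxybenzyloxy)-3-methylpent-3-en-1-yl]-4-isopropyl-2-methylcyclopent-2-en-1-yl acetate (mixture of epimers at C6)
Conditions: CrCl2 (4 equiv), NiCl2 (1 mol %), DMF, rt
Reagents that add atoms: none
Why: Nozaki–Hiyama–Kishi coupling (nickel-catalysed formation of the alkenylchromium species and its addition to the aldehyde) forms the C5–C6 bond in the presence of the free tertiary hydroxyl and the acetate, and the configuration at C6 is irrelevant because C6 becomes trigonal in step 16.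

Step 12
Reactants: 14 (1S,4S)-4-hydroxy-3-[(E)-1-hydroxy-5-(4-methoxybenzyloxy)-3-methylpent-3-en-1-yl]-4-isopropyl-2-methylcyclopent-2-en-1-yl acetate
Product: 15 (1S,4S)-4-hydroxy-4-isopropyl-3-[(E)-1-(methoxycarbonyloxy)-5-(4-methoxybenzyloxy)-3-methylpent-3-en-1-yl]-2-methylcyclopent-2-en-1-yl acetate (C6 epimers)
Conditions: ClCO2Me, pyridine, DMAP (cat.), CH2Cl2, 0 °C
Reagents that add atoms: methyl chloroformate, COC(=O)Cl
Why: Carbonate formation takes place at the secondary allylic C6 hydroxyl only (the tertiary C4 hydroxyl is inert) and installs the leaving group for the allylation.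

Step 13
Reactants: 15 the C6 methyl carbonate
Product: 16 (1S,4S)-4-hydroxy-3-[(E)-5-hydroxy-1-(methoxycarbonyloxy)-3-methylpent-3-en-1-yl]-4-isopropyl-2-methylcyclopent-2-en-1-yl acetate (C6 epimers)
Conditions: DDQ, CH2Cl2/pH 7 buffer, 0 °C
Reagents that add atoms: none
Why: Oxidative cleavage of the 4-methoxybenzyl ether by DDQ (hydride abstraction, hydrolysis of the oxocarbenium ion) frees the primary allylic C10 hydroxyl, while carbonate and acetate are inert.

Step 14
Reactants: 16 the (E)-allylic alcohol
Product: 17 (1S,4S)-4-hydroxy-3-{2-[(2R,3R)-3-(hydroxymethyl)-2-methyloxiran-2-yl]-1-(methoxycarbonyloxy)ethyl}-4-isopropyl-2-methylcyclopent-2-en-1-yl acetate (C6 epimers)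
Conditions: Ti(OiPr)4 (10 mol %), D-(−)-diethyl tartrate (12 mol %), t-BuOOH, 4 Å MS, CH2Cl2, −20 °C
Reagents that add atoms: tert-butyl hydroperoxide, CC(C)(C)OO
Why: Sharpless asymmetric epoxidation of the (E)-3,3-disubstituted primary allylic alcohol, in which the D-(−)-tartrate complex delivers oxygen to the face that gives the (2R,3R)-epoxy alcohol, sets C8 and C9 under reagent control with C7 and C10 trans on the oxirane, and the tetrasubstituted ring alkene, whose only free allylic hydroxyl is tertiary and hindered, is not epoxidised.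

Step 15
Reactants: 17 the (2R,3R)-epoxy alcohol
Product: 18 (1S,4S)-3-{2-[(2R,3S)-3-formyl-2-methyloxiran-2-yl]-1-(methoxycarbonyloxy)ethyl}-4-hydroxy-4-isopropyl-2-methylcyclopent-2-en-1-yl acetate (same oxirane geometry as 17; C6 epimers)
Conditions: Dess–Martin periodinane, NaHCO3, CH2Cl2, 0 °C
Reagents that add atoms: none
Why: Dess–Martin oxidation gives the α,β-epoxy aldehyde without touching the tertiary alcohol, and C9 is not epimerised because an oxirane carbon is not enolised under these conditions.

Step 16
Reactants: 18 the epoxy aldehyde carbonate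
Product: 20 2β-acetoxy-8β,9α-epoxydauc-5-ene-4β,10α-diol (1β-methyl, 4α-isopropyl, 8α-methyl), via allylindium species 19 (not isolated)
Conditions: Pd(PPh3)4 (10 mol %), InI (2 equiv), THF (2 mM), rt; aq. NH4Cl
Reagents that add atoms: none
Why: Zerovalent palladium ionises the C6 carbonate (loss of CO2 and methoxide) to a π-allyl complex across C6–C5–C1, InI reduces it to an allylindium species that equilibrates between its two C6 epimers, and this adds through its γ-terminus C1 to the tethered aldehyde in a six-membered, metal-bridged transition state. The closest known reactions are the palladium/indium umpolung allylation of aldehydes with allylic carbonates and intramolecular Nozaki–Hiyama–Kishi allylations that create quaternary carbons. The ring C1–C5–C6–C7–C8–C9–C10 is closed by the C1–C10 bond with the allyl unit kept inside the new ring, where it ends as the C5=C6 alkene; attack through C6 would need a cyclopentane around the trans-oxirane and is excluded. C1 is set by the face of the cyclopentene that C10 can reach: the fixed twist of the (8R,9R)-oxirane, in which C7 and C10 lie on opposite sides, should let the chain reach only the α face, which is also the face anti to the C2 acetoxy group, so the methyl group ends up β. C10 is set by the cyclic transition state, in which the carbonyl oxygen must lie below C6 where indium sits, so that the hydroxyl ends up α. The step needs γ-regioselectivity (secured by the tether and by indium resting on the less substituted terminus) and chemoselectivity (the carbonate ionises faster than the C2 acetate and the non-allylic oxirane is inert to zerovalent palladium), and the strain of a trans-fused oxirane in a cycloheptene has to be paid by the exergonic C–C bond formation under high dilution.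

Step 17
Reactants: 20 2β-acetoxy-8β,9α-epoxydauc-5-ene-4β,10α-diol
Product: 22 2β-acetoxy-8β,9α-epoxy-4β-hydroxy-5αH-daucane-6α,10α-diyl dimethylsilyl ether (six-membered oxasilacycle: Si on C6, O on C10), via dimethylsilyl ether 21 (not isolated)
Conditions: ClSiHMe2 (1.1 equiv), Et3N, CH2Cl2, 0 °C; then Pt2[(CH2=CHSiMe2)2O]3 (Karstedt catalyst, 1 mol %), PhMe, 50 °C
Reagents that add atoms: chlorodimethylsilane, C[SiH](C)Cl
Why: Silylation of the secondary C10 hydroxyl followed by platinum-catalysed intramolecular hydrosilylation (Tamao–Ito type) should deliver silicon to C6 and hydrogen to C5 in a syn fashion from the α face on which the C10 oxygen sits, closing a six-membered oxasilacycle because the fully substituted C5 cannot take silicon, which sets H-5 α (trans ring fusion) and the C6–Si bond α.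

Step 18
Reactants: 22 the cyclic siloxane
Product: 23 2β-acetoxy-8β,9α-epoxy-5αH-daucane-4β,6α,10α-triol
Conditions: H2O2 (30 %), KF, KHCO3, THF/MeOH, rt
Reagents that add atoms: hydrogen peroxide, OO
Why: Tamao–Fleming oxidation converts the C6–Si bond into C6–OH with retention of configuration and frees the C10 hydroxyl, while the buffered peroxide should leave the oxirane and the hindered acetate intact.

Step 19
Reactants: 23 2β-acetoxy-8β,9α-epoxy-5αH-daucane-4β,6α,10α-triol; 24 3,4-dimethoxybenzoyl chloride
Product: 25 2β-acetoxy-8β,9α-epoxy-4β,10α-dihydroxy-5αH-daucan-6α-yl 3,4-dimethoxybenzoate (target)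
Conditions: 24 (1.05 equiv), Et3N, DMAP (cat.), CH2Cl2, −20 → 0 °C
Reagents that add atoms: none
Why: DMAP-catalysed acylation should take place at the secondary C6 hydroxyl, which is far more accessible than the C10 hydroxyl flanked by the quaternary C1 and the oxirane and than the tertiary C4 hydroxyl.

Compound list
1 | (S)-4-(tert-butyldimethylsilyloxy)cyclopent-2-en-1-one | O=C1C=C[C@@H](O[Si](C)(C)C(C)(C)C)C1 | starting material
2 | trans-4-(tert-butyldimethylsilyloxy)-3-methyl-1-(trimethylsilyloxy)cyclopent-1-ene | C[Si](C)(C)OC1=C[C@H](C)[C@@H](O[Si](C)(C)C(C)(C)C)C1 | intermediate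
3 | (S)-4-(tert-butyldimethylsilyloxy)-3-methylcyclopent-2-en-1-one | O=C1C=C(C)[C@@H](O[Si](C)(C)C(C)(C)C)C1 | intermediate
4 | (S)-4-(tert-butyldimethylsilyloxy)-2-iodo-3-methylcyclopent-2-en-1-one | O=C1C(I)=C(C)[C@@H](O[Si](C)(C)C(C)(C)C)C1 | intermediate
5 | (1S,4S)-4-(tert-butyldimethylsilyloxy)-2-iodo-1-isopropyl-3-methylcyclopent-2-en-1-ol (hydroxyl cis to the silyloxy group) | IC1=C(C)[C@@H](O[Si](C)(C)C(C)(C)C)C[C@]1(O)C(C)C | intermediate
6 | (1S,4S)-2-iodo-1-isopropyl-3-methylcyclopent-2-ene-1,4-diol | IC1=C(C)[C@@H](O)C[C@]1(O)C(C)C | intermediate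
7 | (1S,4S)-4-hydroxy-3-iodo-4-isopropyl-2-methylcyclopent-2-en-1-yl acetate | IC1=C(C)[C@@H](OC(C)=O)C[C@]1(O)C(C)C | intermediate
8 | tert-butyl(but-3-yn-1-yloxy)dimethylsilane | C#CCCO[Si](C)(C)C(C)(C)C | starting material
9 | (E)-[4-(tert-butyldimethylsilyloxy)-2-methylbut-1-en-1-yl]dimethylalane | C[Al](C)/C=C(C)/CCO[Si](C)(C)C(C)(C)C | intermediate
10 | (E)-5-(tert-butyldimethylsilyloxy)-3-methylpent-2-en-1-ol | OC/C=C(C)/CCO[Si](C)(C)C(C)(C)C | intermediate
11 | (E)-tert-butyl{[5-(4-methoxybenzyloxy)-3-methylpent-3-en-1-yl]oxy}dimethylsilane | COc1ccc(COC/C=C(C)/CCO[Si](C)(C)C(C)(C)C)cc1 | intermediate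
12 | (E)-5-(4-methoxybenzyloxy)-3-methylpent-3-en-1-ol | COc1ccc(COC/C=C(C)/CCO)cc1 | intermediate
13 | (E)-5-(4-methoxybenzyloxy)-3-methylpent-3-enal | COc1ccc(COC/C=C(C)/CC=O)cc1 | intermediate
14 | (1S,4S)-4-hydroxy-3-[(E)-1-hydroxy-5-(4-methoxybenzyloxy)-3-methylpent-3-en-1-yl]-4-isopropyl-2-methylcyclopent-2-en-1-yl acetate (C6 epimers) | COc1ccc(COC/C=C(C)/CC(O)C2=C(C)[C@@H](OC(C)=O)C[C@]2(O)C(C)C)cc1 | intermediate
15 | (1S,4S)-4-hydroxy-4-isopropyl-3-[(E)-1-(methoxycarbonyloxy)-5-(4-methoxybenzyloxy)-3-methylpent-3-en-1-yl]-2-methylcyclopent-2-en-1-yl acetate (C6 epimers) | COc1ccc(COC/C=C(C)/CC(OC(=O)OC)C2=C(C)[C@@H](OC(C)=O)C[C@]2(O)C(C)C)cc1 | intermediate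
16 | (1S,4S)-4-hydroxy-3-[(E)-5-hydroxy-1-(methoxycarbonyloxy)-3-methylpent-3-en-1-yl]-4-isopropyl-2-methylcyclopent-2-en-1-yl acetate (C6 epimers) | OC/C=C(C)/CC(OC(=O)OC)C1=C(C)[C@@H](OC(C)=O)C[C@]1(O)C(C)C | intermediate
17 | (1S,4S)-4-hydroxy-3-{2-[(2R,3R)-3-(hydroxymethyl)-2-methyloxiran-2-yl]-1-(methoxycarbonyloxy)ethyl}-4-isopropyl-2-methylcyclopent-2-en-1-yl acetate (C6 epimers) | COC(=O)OC(C[C@@]1(C)O[C@@H]1CO)C1=C(C)[C@@H](OC(C)=O)C[C@]1(O)C(C)C | intermediate
18 | (1S,4S)-3-{2-[(2R,3S)-3-formyl-2-methyloxiran-2-yl]-1-(methoxycarbonyloxy)ethyl}-4-hydroxy-4-isopropyl-2-methylcyclopent-2-en-1-yl acetate (C6 epimers) | COC(=O)OC(C[C@@]1(C)O[C@@H]1C=O)C1=C(C)[C@@H](OC(C)=O)C[C@]1(O)C(C)C | intermediate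
19 | allylindium iodide methoxide with indium on C6 of the C6–C5–C1 allyl unit of 18 (carbonate replaced by indium) | CO[In](I)C(C[C@@]1(C)O[C@@H]1C=O)C1=C(C)[C@@H](OC(C)=O)C[C@]1(O)C(C)C | intermediate
20 | 2β-acetoxy-8β,9α-epoxydauc-5-ene-4β,10α-diol | C1C[C@@]2(C)O[C@@H]2[C@H](O)[C@]2(C)[C@@H](OC(C)=O)C[C@](O)(C(C)C)C2=1 | intermediate
21 | 2β-acetoxy-10α-(dimethylsilyloxy)-8β,9α-epoxydauc-5-en-4β-ol | C1C[C@@]2(C)O[C@@H]2[C@H](O[SiH](C)C)[C@]2(C)[C@@H](OC(C)=O)C[C@](O)(C(C)C)C2=1 | intermediate
22 | 2β-acetoxy-8β,9α-epoxy-4β-hydroxy-5αH-daucane-6α,10α-diyl dimethylsilyl ether (Si on C6, O on C10) | C[Si]1(C)[C@@H]2C[C@@]3(C)O[C@@H]3[C@H](O1)[C@]3(C)[C@@H](OC(C)=O)C[C@](O)(C(C)C)[C@@H]23 | intermediate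
23 | 2β-acetoxy-8β,9α-epoxy-5αH-daucane-4β,6α,10α-triol | O[C@@H]1C[C@@]2(C)O[C@@H]2[C@H](O)[C@]2(C)[C@@H](OC(C)=O)C[C@](O)(C(C)C)[C@@H]12 | intermediate
24 | 3,4-dimethoxybenzoyl chloride | COc1ccc(C(=O)Cl)cc1OC | starting material
25 | 2β-acetoxy-8β,9α-epoxy-4β,10α-dihydroxy-5αH-daucan-6α-yl 3,4-dimethoxybenzoate | COc1ccc(C(=O)O[C@@H]2C[C@@]3(C)O[C@@H]3[C@H](O)[C@]3(C)[C@@H](OC(C)=O)C[C@](O)(C(C)C)[C@@H]23)cc1OC | target

Total step count: 19. Longest linear sequence: 15 steps (steps 1–6 and 11–19 from compound 1); steps 7–10 are a four-step side branch from compound 8.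

Steps most likely to fail

Step 16. The allylindium species may be protonated, may eliminate or may add intermolecularly before the strained ring closes, because the metal-bridged transition state has to span C6 and C10 with only three atoms. The fallback replaces the metal-bridged addition by the fluoride-triggered addition of an isolable allylsilane through an open transition state. It sets out from 17: Pd2(dba)3 (5 mol %) and hexamethyldisilane in DMF should replace the carbonate by a trimethylsilyl group at the less hindered allyl terminus and give the C6 trimethylsilyl analogue of 17 F1. Dess–Martin periodinane (NaHCO3, CH2Cl2) should then give the C6 trimethylsilyl epoxy aldehyde F2. TBAF in THF at high dilution should generate the allyl anion equivalent, which adds through C1 to the aldehyde (fluoride-promoted intramolecular Hosomi–Sakurai reaction), and the route is rejoined at 20.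

Step 17. Silicon may be delivered to C5 instead of C6, or the alkene may migrate on platinum, so that the syn delivery of H-5 and O-6 from the α face is lost. The fallback uses hydroboration with borane itself instead of the silicon tether. It sets out from 20: BH3·SMe2 (THF, 0 °C) first binds the α-oriented C10 oxygen and should then add boron to the less substituted C6 and hydrogen to C5 on the face away from the angular methyl group. Aqueous work-up should give 2β-acetoxy-8β,9α-epoxy-4β,10α-dihydroxy-5αH-daucan-6α-ylboronic acid F3. NaBO3·4H2O (THF/H2O) oxidises the C–B bond with retention, and the route is rejoined at 23.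

Step 11. Oxidative addition of the hindered, tetrasubstituted alkenyl iodide may be slow, and the skipped aldehyde may isomerise into conjugation on the Lewis-acidic chromium salts before it is captured. The fallback adds a preformed alkenylmagnesium/cerium reagent at low temperature and moves the protecting-group exchange behind the coupling. It sets out from 5 and 13: i-PrMgCl·LiCl (2.2 equiv, THF, −20 °C; alkoxide formation, then iodine–magnesium exchange), CeCl3 and 13 at −78 °C should give the C2 tert-butyldimethylsilyl ether analogue of 14 F4. ClCO2Me/pyridine should give its C6 methyl carbonate F5. TBAF/AcOH should free the C2 hydroxyl to give the C2 alcohol analogue of 15 F6. Ac2O/pyridine/DMAP acetylates C2–OH and rejoins the route at 15.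

Further compounds
F1 | step 16 | (1S,4S)-4-hydroxy-3-{2-[(2R,3R)-3-(hydroxymethyl)-2-methyloxiran-2-yl]-1-(trimethylsilyl)ethyl}-4-isopropyl-2-methylcyclopent-2-en-1-yl acetate (C6 epimers) | C[Si](C)(C)C(C[C@@]1(C)O[C@@H]1CO)C1=C(C)[C@@H](OC(C)=O)C[C@]1(O)C(C)C
F2 | step 16 | (1S,4S)-3-{2-[(2R,3S)-3-formyl-2-methyloxiran-2-yl]-1-(trimethylsilyl)ethyl}-4-hydroxy-4-isopropyl-2-methylcyclopent-2-en-1-yl acetate (C6 epimers) | C[Si](C)(C)C(C[C@@]1(C)O[C@@H]1C=O)C1=C(C)[C@@H](OC(C)=O)C[C@]1(O)C(C)C
F3 | step 17 | 2β-acetoxy-8β,9α-epoxy-4β,10α-dihydroxy-5αH-daucan-6α-ylboronic acid | OB(O)[C@@H]1C[C@@]2(C)O[C@@H]2[C@H](O)[C@]2(C)[C@@H](OC(C)=O)C[C@](O)(C(C)C)[C@@H]12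
F4 | step 11 | (1S,4S)-4-(tert-butyldimethylsilyloxy)-2-[(E)-1-hydroxy-5-(4-methoxybenzyloxy)-3-methylpent-3-en-1-yl]-1-isopropyl-3-methylcyclopent-2-en-1-ol (C6 epimers) | COc1ccc(COC/C=C(C)/CC(O)C2=C(C)[C@@H](O[Si](C)(C)C(C)(C)C)C[C@]2(O)C(C)C)cc1
F5 | step 11 | C6 methyl carbonate of F4 | COc1ccc(COC/C=C(C)/CC(OC(=O)OC)C2=C(C)[C@@H](O[Si](C)(C)C(C)(C)C)C[C@]2(O)C(C)C)cc1
F6 | step 11 | (1S,4S)-1-isopropyl-2-[(E)-1-(methoxycarbonyloxy)-5-(4-methoxybenzyloxy)-3-methylpent-3-en-1-yl]-3-methylcyclopent-2-ene-1,4-diol (C6 epimers) | COc1ccc(COC/C=C(C)/CC(OC(=O)OC)C2=C(C)[C@@H](O)C[C@]2(O)C(C)C)cc1
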